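**Strategy.** The route rests on disconnecting the C2–C3 bond of the dihydropyran ring. An open-chain aryl sec-alkyl ether, whose O-bearing carbon (future C2) already carries the methyl group, the triene chain and the correct configuration, is cyclised by dirhodium-carbenoid insertion of an ortho diazoacetyl carbon (future C3) into that tertiary C–H bond. One operation closes the pyran ring and turns a C–H stereocentre into the quaternary C2 stereocentre with retention. The step exploits the activation of the C2–H bond by ring oxygen O1 and the fully substituted benzene ring, which offers the carbenoid no aromatic C–H. The C4 carbonyl and the phenol pivalate are then removed together.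

Key step: step 6

Assumption: (5E,9E)-farnesylacetone 1 is taken as purchasable in geometrically pure form. Chroman numbering (O1, C2, C3, C4, C4a, C5–C8, C8a) is used for all cyclised compounds.

**Step 1**
Reactants: 1 (5E,9E)-6,10,14-trimethylpentadeca-5,9,13-trien-2-one (farnesylacetone)
Product: 2 (2S,5E,9E)-6,10,14-trimethylpentadeca-5,9,13-trien-2-ol
Conditions: (S)-selective alcohol dehydrogenase ADH-A (Rhodococcus ruber), NADH (cat.), 2-propanol (20 vol %), phosphate buffer pH 7.5, 30 °C
Reagents that add atoms: none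
Why: Biocatalytic transfer hydrogenation of a methyl ketone, in which the enzyme should deliver hydride from NADH to the Re face (methyl as the small group) and so set the (S)-carbinol centre, with 2-propanol as terminal reductant.

**Step 2**
Reactants: 3 2,3,5-trimethylhydroquinone
Product: 4 1-(2,5-dihydroxy-3,4,6-trimethylphenyl)ethan-1-one
Conditions: AcOH, BF3·OEt2, 100 °C; aqueous NaOAc work-up
Reagents that add atoms: acetic acid, CC(=O)O
Why: Friedel–Crafts acylation (Fries-type O-to-C acyl transfer) can only take place at the single unsubstituted ring position, which lies ortho to a hydroxyl group.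

**Step 3**
Reactants: 4 1-(2,5-dihydroxy-3,4,6-trimethylphenyl)ethan-1-one
Product: 5 3-acetyl-4-hydroxy-2,5,6-trimethylphenyl pivalate
Conditions: PivCl (1.05 equiv), Et3N, DMAP (cat.), CH2Cl2, 0 °C
Reagents that add atoms: pivaloyl chloride, CC(C)(C)C(=O)Cl
Why: Selective O-acylation, since the hydroxyl ortho to the acetyl group is tied up in an intramolecular hydrogen bond and the other one should react first; the non-enolisable, hindered pivalate is chosen to survive the strong base of step 5.

**Step 4**
Reactants: 5 3-acetyl-4-hydroxy-2,5,6-trimethylphenyl pivalate; 2 (2S,5E,9E)-6,10,14-trimethylpentadeca-5,9,13-trien-2-ol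
Product: 6 3-acetyl-2,5,6-trimethyl-4-{[(2R,5E,9E)-6,10,14-trimethylpentadeca-5,9,13-trien-2-yl]oxy}phenyl pivalate
Conditions: PPh3, DIAD, toluene, 0 °C → rt (high concentration)
Reagents that add atoms: none
Why: Mitsunobu reaction, in which the phenol displaces the oxyphosphonium group in an SN2 step with inversion, so that the (S)-alcohol should give the (R)-configured ether carbon (future C2).

**Step 5**
Reactants: 6 3-acetyl-2,5,6-trimethyl-4-{[(2R,5E,9E)-6,10,14-trimethylpentadeca-5,9,13-trien-2-yl]oxy}phenyl pivalate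
Product: 8 3-(2-diazoacetyl)-2,5,6-trimethyl-4-{[(2R,5E,9E)-6,10,14-trimethylpentadeca-5,9,13-trien-2-yl]oxy}phenyl pivalate, via trifluoroacetyl diketone 7 (not isolated)
Conditions: LiN(SiMe3)2, THF, −78 °C; CF3CO2CH2CF3; dilute HCl work-up; then MsN3, Et3N, H2O (1 equiv), MeCN, rt
Reagents that add atoms: methanesulfonyl azide, CS(=O)(=O)N=[N+]=[N-] (the two nitrogen atoms of the diazo group); 2,2,2-trifluoroethyl trifluoroacetate, O=C(OCC(F)(F)F)C(F)(F)F (trifluoroacetyl group of 7 only)
Why: Regitz-type deacylative diazo transfer, in which the methyl ketone is activated as its trifluoroacetyl 1,3-diketone, which takes up the diazo group and loses the trifluoroacetyl group to the sulfonamide; the ether stereocentre has no acidic hydrogen and is not touched.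

**Step 6**
Reactants: 8 3-(2-diazoacetyl)-2,5,6-trimethyl-4-{[(2R,5E,9E)-6,10,14-trimethylpentadeca-5,9,13-trien-2-yl]oxy}phenyl pivalate
Product: 9 (2R)-2,5,7,8-tetramethyl-4-oxo-2-[(3E,7E)-4,8,12-trimethyltrideca-3,7,11-trien-1-yl]-3,4-dihydro-2H-chromen-6-yl pivalate
Conditions: Rh2(OAc)4 (1 mol %), CH2Cl2, slow addition of 8 by syringe pump at high dilution, rt → 40 °C
Reagents that add atoms: none
Why: Rh2(OAc)4 decomposes the diazo ketone to an electrophilic rhodium carbenoid at the future C3, which inserts through a three-centre, hydride-transfer-like transition state into the tertiary C–H bond at the future C2, forming C2–C3 and releasing the catalyst. The closest known reaction type is the dirhodium-catalysed intramolecular C–H insertion of 2-alkoxyaryl diazomethyl ketones to chroman-4-ones and, for the stereochemistry, carbenoid insertion into tertiary C–H stereocentres with retention. The dihydropyran ring (O1–C2–C3–C4–C4a–C8a) closes in a 1,6-insertion mode, which should be favoured here because the only 1,5-positions are the ether oxygen and the non-activated primary C–H of the C5 methyl group. The new quaternary stereocentre C2 is controlled by the substrate alone: carbon enters on the face from which hydrogen leaves, so the (R)-ether carbon of 8 should become (R)-C2 of 9 with retention. The step needs site selectivity for this C–H bond over oxonium ylide formation at O1, cyclopropanation of the three trisubstituted olefins and insertion elsewhere; it is secured by the activation of the tertiary C–H bond by O1, by the fully substituted benzene ring, by the distance of the olefins (nine-membered or larger rings) and by slow addition at high dilution.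

**Step 7**
Reactants: 9 (2R)-2,5,7,8-tetramethyl-4-oxo-2-[(3E,7E)-4,8,12-trimethyltrideca-3,7,11-trien-1-yl]-3,4-dihydro-2H-chromen-6-yl pivalate
Product: 11 (2R)-2,5,7,8-tetramethyl-2-[(3E,7E)-4,8,12-trimethyltrideca-3,7,11-trien-1-yl]-3,4-dihydro-2H-chromen-6-ol ((R)-α-tocotrienol), via chromane-4,6-diol 10 (not isolated)
Conditions: LiAlH4, AlCl3, Et2O, 0 °C → reflux, under argon; aqueous potassium sodium tartrate work-up
Reagents that add atoms: none
Why: Mixed chloroalane reduction, in which the aryl ketone is reduced to the benzylic aluminium alkoxide, which ionises with help from the ortho ring oxygen and takes up a second hydride to give the C4 methylene group, while the pivalate is cleaved reductively; no enolate forms, so C2 cannot open by retro-oxa-Michael reaction and keeps its configuration.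

**Compound list**
1 | (5E,9E)-6,10,14-trimethylpentadeca-5,9,13-trien-2-one (farnesylacetone) | CC(C)=CCC/C(C)=C/CC/C(C)=C/CCC(C)=O | starting material
2 | (2S,5E,9E)-6,10,14-trimethylpentadeca-5,9,13-trien-2-ol | CC(C)=CCC/C(C)=C/CC/C(C)=C/CC[C@H](C)O | intermediate
3 | 2,3,5-trimethylhydroquinone | Cc1cc(O)c(C)c(C)c1O | starting material
4 | 1-(2,5-dihydroxy-3,4,6-trimethylphenyl)ethan-1-one | CC(=O)c1c(O)c(C)c(C)c(O)c1C | intermediate
5 | 3-acetyl-4-hydroxy-2,5,6-trimethylphenyl pivalate | CC(=O)c1c(O)c(C)c(C)c(OC(=O)C(C)(C)C)c1C | intermediate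
6 | 3-acetyl-2,5,6-trimethyl-4-{[(2R,5E,9E)-6,10,14-trimethylpentadeca-5,9,13-trien-2-yl]oxy}phenyl pivalate | CC(C)=CCC/C(C)=C/CC/C(C)=C/CC[C@@H](C)Oc1c(C)c(C)c(OC(=O)C(C)(C)C)c(C)c1C(C)=O | intermediate
7 | 2,5,6-trimethyl-3-(4,4,4-trifluoro-3-oxobutanoyl)-4-{[(2R,5E,9E)-6,10,14-trimethylpentadeca-5,9,13-trien-2-yl]oxy}phenyl pivalate | CC(C)=CCC/C(C)=C/CC/C(C)=C/CC[C@@H](C)Oc1c(C)c(C)c(OC(=O)C(C)(C)C)c(C)c1C(=O)CC(=O)C(F)(F)F | intermediate (not isolated)
8 | 3-(2-diazoacetyl)-2,5,6-trimethyl-4-{[(2R,5E,9E)-6,10,14-trimethylpentadeca-5,9,13-trien-2-yl]oxy}phenyl pivalate | CC(C)=CCC/C(C)=C/CC/C(C)=C/CC[C@@H](C)Oc1c(C)c(C)c(OC(=O)C(C)(C)C)c(C)c1C(=O)C=[N+]=[N-] | intermediate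
9 | (2R)-2,5,7,8-tetramethyl-4-oxo-2-[(3E,7E)-4,8,12-trimethyltrideca-3,7,11-trien-1-yl]-3,4-dihydro-2H-chromen-6-yl pivalate | CC(C)=CCC/C(C)=C/CC/C(C)=C/CC[C@]1(C)CC(=O)c2c(C)c(OC(=O)C(C)(C)C)c(C)c(C)c2O1 | intermediate
10 | (2R)-2,5,7,8-tetramethyl-2-[(3E,7E)-4,8,12-trimethyltrideca-3,7,11-trien-1-yl]chromane-4,6-diol (C4 epimers, present as aluminium alkoxide) | CC(C)=CCC/C(C)=C/CC/C(C)=C/CC[C@]1(C)CC(O)c2c(C)c(O)c(C)c(C)c2O1 | intermediate (not isolated)
11 | (2R)-2,5,7,8-tetramethyl-2-[(3E,7E)-4,8,12-trimethyltrideca-3,7,11-trien-1-yl]-3,4-dihydro-2H-chromen-6-ol ((R)-α-tocotrienol) | CC(C)=CCC/C(C)=C/CC/C(C)=C/CC[C@]1(C)CCc2c(C)c(O)c(C)c(C)c2O1 | target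

**Step count.** Total: 7 steps. Longest linear sequence: 6 steps (steps 2–7, from 3).

**Steps most likely to fail**

1. Step 6 (key step). The carbenoid may be diverted to the lone pair of O1 (oxonium ylide, then 1,2-shift to a benzofuranone), or the insertion may turn stepwise through a planar oxocarbenium ion and erode the configuration at C2. The fallback sets out from 4 and 1 and comes back at 9. A Kabbe condensation of 4 with 1 (pyrrolidine, toluene, reflux; enamine aldol condensation, then ring closure by oxa-Michael addition) should give racemic 6-hydroxy-2,5,7,8-tetramethyl-2-[(3E,7E)-4,8,12-trimethyltrideca-3,7,11-trien-1-yl]chroman-4-one F1. Pivaloylation (PivCl, Et3N, DMAP, CH2Cl2) should give the racemic pivalate F2, which is resolved by preparative chromatography on a cellulose tris(3,5-dimethylphenylcarbamate) stationary phase to give 9. The unwanted (S)-configured chromanone pivalate F3 is returned to F2 with pyrrolidine (retro-oxa-Michael/oxa-Michael) and recycled.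

2. Step 4. Substitution at a doubly ortho-substituted, hydrogen-bonded phenol may be so slow that the activated alcohol eliminates or alkylates the reduced azodicarboxylate. The fallback sets out from 2 and comes back at 6. MsCl and Et3N (CH2Cl2, 0 °C) convert 2 into (2S,5E,9E)-6,10,14-trimethylpentadeca-5,9,13-trien-2-yl methanesulfonate F4, with retention. The pre-formed caesium phenoxide of 5 (Cs2CO3, DMF, 50 °C) is then alkylated with F4 in a Williamson etherification with inversion, to give 6.

3. Step 7. Ionisation at C4 under the Lewis-acidic hydride may be followed by loss of a proton to the chromene, or by capture of the cation by a side-chain olefin in place of hydride; the pivalate may also be cleaved incompletely. The fallback sets out from 9 and comes back at 11 without passing through a carbocation. Condensation of 9 with TsNHNH2 (EtOH, cat. AcOH, 60 °C) gives the (2R)-chroman-4-one tosylhydrazone pivalate F5. Reduction with catecholborane (CHCl3, 0 °C), then NaOAc·3H2O at reflux, should give (R)-α-tocotrienyl pivalate F6. LiAlH4 (THF, 0 °C) then cleaves the ester to 11.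

**Further compounds**
F1 | step 6 | racemic 6-hydroxy-2,5,7,8-tetramethyl-2-[(3E,7E)-4,8,12-trimethyltrideca-3,7,11-trien-1-yl]chroman-4-one | CC(C)=CCC/C(C)=C/CC/C(C)=C/CCC1(C)CC(=O)c2c(C)c(O)c(C)c(C)c2O1
F2 | step 6 | racemic 2,5,7,8-tetramethyl-4-oxo-2-[(3E,7E)-4,8,12-trimethyltrideca-3,7,11-trien-1-yl]chroman-6-yl pivalate | CC(C)=CCC/C(C)=C/CC/C(C)=C/CCC1(C)CC(=O)c2c(C)c(OC(=O)C(C)(C)C)c(C)c(C)c2O1
F3 | step 6 | (2S)-2,5,7,8-tetramethyl-4-oxo-2-[(3E,7E)-4,8,12-trimethyltrideca-3,7,11-trien-1-yl]chroman-6-yl pivalate | CC(C)=CCC/C(C)=C/CC/C(C)=C/CC[C@@]1(C)CC(=O)c2c(C)c(OC(=O)C(C)(C)C)c(C)c(C)c2O1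
F4 | step 4 | (2S,5E,9E)-6,10,14-trimethylpentadeca-5,9,13-trien-2-yl methanesulfonate | CC(C)=CCC/C(C)=C/CC/C(C)=C/CC[C@H](C)OS(C)(=O)=O
F5 | step 7 | (2R)-2,5,7,8-tetramethyl-4-(2-tosylhydrazinylidene)-2-[(3E,7E)-4,8,12-trimethyltrideca-3,7,11-trien-1-yl]chroman-6-yl pivalate | CC(C)=CCC/C(C)=C/CC/C(C)=C/CC[C@]1(C)CC(=NNS(=O)(=O)c3ccc(C)cc3)c2c(C)c(OC(=O)C(C)(C)C)c(C)c(C)c2O1
F6 | step 7 | (2R)-2,5,7,8-tetramethyl-2-[(3E,7E)-4,8,12-trimethyltrideca-3,7,11-trien-1-yl]chroman-6-yl pivalate | CC(C)=CCC/C(C)=C/CC/C(C)=C/CC[C@]1(C)CCc2c(C)c(OC(=O)C(C)(C)C)c(C)c(C)c2O1
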